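Numbering used throughout: lactone ring O1–C2(=O)–C3=C4–C5–C6; side chain C7–C21 with carbinol carbons C8, C10, C12 and the nonyl tail C13–C21.
Retrosynthesis: the dihydropyranone ring is cut at C3=C4 and O1–C6 together. In this ring O1 sits on C6, the carbon β to C4, so C4–C5–C6 is a 2-enal (aldehyde carbon C4, β-carbon C6) and O1–C2–C3 is a carboxymethyl phosphorus ylide. Next come C5=C6 (cross-metathesis) and C7–C8, C9–C10, C11–C12 (three carbonyl allylations).
Forward: the chain grows from 1-decanol by three rounds of one operation pair (iridium-catalyzed allylation of a primary alcohol with allyl acetate, then ozonolysis/reduction). The last allyl group becomes the enal, the only ring (the lactone) is closed last, and one acid treatment unmasks the triol.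
Stereochemistry: C12, C10 and C8 each come from one antipode of a single iridium catalyst (the same antipode twice for the 10,12-syn pair, the other for C8 anti to C10). C6 comes from the chiral amine catalyst of the ring-forming step, and the ring alkene is cis because it is formed inside the six-membered ring.
Key step: step 9
Assumption: the iridium catalyst carrying (S)-BINAP is taken to attack the aldehyde face that gives an R carbinol from an unbranched alkyl aldehyde; if the sense is the reverse, the two BINAP antipodes change places in steps 1, 3 and 6.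

Step 1
Reactants: 1 1-decanol; 2 allyl acetate
Product: 4 (R)-tridec-1-en-4-ol, via decanal 3 (not isolated)
Conditions: 2 (excess), [Ir(cod)Cl]2 (2.5 mol%), (S)-BINAP (5 mol%), 4-chloro-3-nitrobenzoic acid (10 mol%), Cs2CO3 (20 mol%), THF, 100 °C, sealed tube
Reagents that add atoms: none
Why: Krische allylation (transfer-hydrogenative carbonyl allylation): the iridium catalyst takes hydrogen from the alcohol to give decanal 3 and, with allyl acetate, forms a cyclometalated allyliridium species that adds to 3 through a closed chair transition state, so the BINAP antipode alone should set C12 as R.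

Step 2
Reactants: 4 (R)-tridec-1-en-4-ol
Product: 6 (R)-dodecane-1,3-diol, via ozonide 5 (not isolated)
Conditions: O3, CH2Cl2, −78 °C; then NaBH4, EtOH, −78 °C to rt
Reagents that add atoms: ozone, [O-][O+]=O
Why: Ozonolysis of the terminal alkene to the secondary ozonide 5 and borohydride reduction in the same flask is a standard alkene-to-alcohol cleavage that leaves the carbinol center untouched.

Step 3
Reactants: 6 (R)-dodecane-1,3-diol; 2 allyl acetate
Product: 8 (4S,6R)-pentadec-1-ene-4,6-diol, via (R)-3-hydroxydodecanal 7 (not isolated)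
Conditions: 2 (excess), [Ir(cod)Cl]2 (2.5 mol%), (S)-BINAP (5 mol%), 4-chloro-3-nitrobenzoic acid (10 mol%), Cs2CO3 (20 mol%), THF, 100 °C, sealed tube
Reagents that add atoms: none
Why: Krische allylation of an unprotected 1,3-diol: only the primary carbinol is dehydrogenated at a useful rate (to aldehyde 7), and the same catalyst antipode as in step 1 should add the allyl group under catalyst control to give the 1,3-syn diol (new center C10).

Step 4
Reactants: 8 (4S,6R)-pentadec-1-ene-4,6-diol
Product: 9 (4S,6R)-4-allyl-2,2-dimethyl-6-nonyl-1,3-dioxane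
Conditions: 2,2-dimethoxypropane, PPTS (cat.), CH2Cl2, rt
Reagents that add atoms: 2,2-dimethoxypropane, COC(C)(C)OC
Why: Acid-catalyzed transacetalization, in which the syn-1,3-diol forms the chair 1,3-dioxane with both alkyl groups equatorial and O10 and O12 stay masked until the last step.

Step 5
Reactants: 9 (4S,6R)-4-allyl-2,2-dimethyl-6-nonyl-1,3-dioxane
Product: 11 2-[(4S,6R)-2,2-dimethyl-6-nonyl-1,3-dioxan-4-yl]ethan-1-ol, via ozonide 10 (not isolated)
Conditions: O3, CH2Cl2, −78 °C; then NaBH4, EtOH, −78 °C to rt
Reagents that add atoms: ozone, [O-][O+]=O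
Why: The same ozonolysis/borohydride cleavage as in step 2, to which the acetonide is inert, returns the chain end to the primary alcohol needed for the next allylation.

Step 6
Reactants: 11 2-[(4S,6R)-2,2-dimethyl-6-nonyl-1,3-dioxan-4-yl]ethan-1-ol; 2 allyl acetate
Product: 13 (2R)-1-[(4S,6R)-2,2-dimethyl-6-nonyl-1,3-dioxan-4-yl]pent-4-en-2-ol, via aldehyde 12 (not isolated)
Conditions: 2 (excess), [Ir(cod)Cl]2 (2.5 mol%), (R)-BINAP (5 mol%), 4-chloro-3-nitrobenzoic acid (10 mol%), Cs2CO3 (20 mol%), THF, 100 °C, sealed tube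
Reagents that add atoms: none
Why: Krische allylation with the antipodal catalyst, whose facial preference should override the weak 1,3-bias of the β-alkoxy aldehyde 12 and set C8 anti to C10.

Step 7
Reactants: 13 (2R)-1-[(4S,6R)-2,2-dimethyl-6-nonyl-1,3-dioxan-4-yl]pent-4-en-2-ol
Product: 14 tert-butyl({(2R)-1-[(4R,6R)-2,2-dimethyl-6-nonyl-1,3-dioxan-4-yl]pent-4-en-2-yl}oxy)dimethylsilane
Conditions: TBSCl, imidazole, DMF, rt
Reagents that add atoms: tert-butyldimethylsilyl chloride, CC(C)(C)[Si](C)(C)Cl
Why: Standard silylation of the secondary alcohol, which keeps O8 from acting as a nucleophile toward the enal and the lactone in steps 8 and 9.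

Step 8
Reactants: 14 tert-butyl({(2R)-1-[(4R,6R)-2,2-dimethyl-6-nonyl-1,3-dioxan-4-yl]pent-4-en-2-yl}oxy)dimethylsilane; 15 crotonaldehyde
Product: 16 (2E,5R)-5-[(tert-butyldimethylsilyl)oxy]-6-[(4R,6R)-2,2-dimethyl-6-nonyl-1,3-dioxan-4-yl]hex-2-enal
Conditions: 15 (5 equiv), second-generation Hoveyda–Grubbs catalyst (5 mol%), CH2Cl2, 40 °C
Reagents that add atoms: none
Why: Olefin cross-metathesis of an unhindered terminal alkene with excess crotonaldehyde should give the E-enal under thermodynamic control, with volatile propene as the only by-product.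

Step 9
Reactants: 16 (2E,5R)-5-[(tert-butyldimethylsilyl)oxy]-6-[(4R,6R)-2,2-dimethyl-6-nonyl-1,3-dioxan-4-yl]hex-2-enal; 17 (carboxymethyl)triphenylphosphonium chloride
Product: 19 (6S)-6-{(2S)-2-[(tert-butyldimethylsilyl)oxy]-3-[(4R,6R)-2,2-dimethyl-6-nonyl-1,3-dioxan-4-yl]propyl}-5,6-dihydro-2H-pyran-2-one, via ylide aldehyde 18 (not isolated)
Conditions: 17 and NaHCO3 (1.3 equiv each), CHCl3, rt, 30 min; then 16, (S)-α,α-diphenylprolinol trimethylsilyl ether (20 mol%), PhCO2H (20 mol%), rt
Reagents that add atoms: none
Why: Proposed new method: the amine condenses with enal 16 to an iminium ion, the carboxylate of 2-(triphenylphosphonio)acetate (made in the flask from 17 and NaHCO3) adds to C6, and hydrolysis of the enamine plus loss of a proton from the P–CH2 group give the ester-stabilized ylide aldehyde 18, which undergoes intramolecular Wittig olefination with loss of Ph3PO. The closest known reaction types are the amine-catalyzed conjugate addition of oxygen nucleophiles (oximes, hydroperoxides, phenols) to 2-enals, the amine-catalyzed Michael/intramolecular Wittig annulation of 2-enals with a carbon-acidic phosphorane, and the intramolecular Wittig closure of β-(phosphoranylideneacetoxy) carbonyl compounds to 5,6-dihydropyran-2-ones; the new element is a carboxylate as the conjugate donor. The lactone ring closes in the Wittig stage by 6-exo-trig attack of ylide carbon C3 on aldehyde carbon C4, and collapse of the oxaphosphetane leaves the C3=C4 bond, which can only be cis in a six-membered ring. C6 is set under catalyst control: the diphenyl(silyloxy)methyl group of the (S)-pyrrolidine covers one face of the E,s-trans iminium ion and O1 should enter from the other, which corresponds to 6S, whereas C8 lies outside the forming ring and should have only a minor influence. The step needs O-addition at C6 before any olefination and needs the reversible, uphill carboxylate addition to be drained: the betaine is not an ylide until its carboxylate has been alkylated (only the resulting ester makes the P–CH2 group acidic), so direct Wittig attack on the enal is switched off, and the irreversible ring closure removes the adduct from the retro-oxa-Michael equilibrium. The O8 silyl ether keeps that oxygen away from C4 and C6, and both protecting groups should tolerate the buffered, near-neutral medium.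

Step 10
Reactants: 19 (6S)-6-{(2S)-2-[(tert-butyldimethylsilyl)oxy]-3-[(4R,6R)-2,2-dimethyl-6-nonyl-1,3-dioxan-4-yl]propyl}-5,6-dihydro-2H-pyran-2-one
Product: 20 (6S)-6-[(2S,4R,6R)-2,4,6-trihydroxypentadecyl]-5,6-dihydro-2H-pyran-2-one
Conditions: HF (48% aq.), MeCN, 0 °C to rt
Reagents that add atoms: none
Why: Acidic global deprotection, in which aqueous HF removes the silyl ether as the silyl fluoride and hydrolyzes the acetonide without touching a stereocenter or opening the conjugated lactone, which is stable to acid but not to base.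

Compound list
1 | 1-decanol | CCCCCCCCCCO | starting material
2 | allyl acetate | CC(=O)OCC=C | starting material
3 | decanal | CCCCCCCCCC=O | intermediate
4 | (R)-tridec-1-en-4-ol | CCCCCCCCC[C@@H](O)CC=C | intermediate
5 | (2R)-1-(1,2,4-trioxolan-3-yl)undecan-2-ol (ozonide, both epimers at the trioxolane carbon) | CCCCCCCCC[C@@H](O)CC1OCOO1 | intermediate
6 | (R)-dodecane-1,3-diol | CCCCCCCCC[C@@H](O)CCO | intermediate
7 | (R)-3-hydroxydodecanal | CCCCCCCCC[C@@H](O)CC=O | intermediate
8 | (4S,6R)-pentadec-1-ene-4,6-diol | CCCCCCCCC[C@@H](O)C[C@@H](O)CC=C | intermediate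
9 | (4S,6R)-4-allyl-2,2-dimethyl-6-nonyl-1,3-dioxane | CCCCCCCCC[C@@H]1C[C@H](CC=C)OC(C)(C)O1 | intermediate
10 | (4R,6R)-2,2-dimethyl-6-nonyl-4-(1,2,4-trioxolan-3-ylmethyl)-1,3-dioxane (ozonide, both epimers at the trioxolane carbon) | CCCCCCCCC[C@@H]1C[C@H](CC2OCOO2)OC(C)(C)O1 | intermediate
11 | 2-[(4S,6R)-2,2-dimethyl-6-nonyl-1,3-dioxan-4-yl]ethan-1-ol | CCCCCCCCC[C@@H]1C[C@H](CCO)OC(C)(C)O1 | intermediate
12 | 2-[(4R,6R)-2,2-dimethyl-6-nonyl-1,3-dioxan-4-yl]acetaldehyde | CCCCCCCCC[C@@H]1C[C@H](CC=O)OC(C)(C)O1 | intermediate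
13 | (2R)-1-[(4S,6R)-2,2-dimethyl-6-nonyl-1,3-dioxan-4-yl]pent-4-en-2-ol | CCCCCCCCC[C@@H]1C[C@H](C[C@H](O)CC=C)OC(C)(C)O1 | intermediate
14 | tert-butyl({(2R)-1-[(4R,6R)-2,2-dimethyl-6-nonyl-1,3-dioxan-4-yl]pent-4-en-2-yl}oxy)dimethylsilane | CCCCCCCCC[C@@H]1C[C@H](C[C@H](O[Si](C)(C)C(C)(C)C)CC=C)OC(C)(C)O1 | intermediate
15 | crotonaldehyde, (E)-but-2-enal | C/C=C/C=O | starting material
16 | (2E,5R)-5-[(tert-butyldimethylsilyl)oxy]-6-[(4R,6R)-2,2-dimethyl-6-nonyl-1,3-dioxan-4-yl]hex-2-enal | CCCCCCCCC[C@@H]1C[C@H](C[C@H](O[Si](C)(C)C(C)(C)C)C/C=C/C=O)OC(C)(C)O1 | intermediate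
17 | (carboxymethyl)triphenylphosphonium chloride | OC(=O)C[P+](c1ccccc1)(c1ccccc1)c1ccccc1.[Cl-] | starting material
18 | (3R,5S)-5-[(tert-butyldimethylsilyl)oxy]-6-[(4R,6R)-2,2-dimethyl-6-nonyl-1,3-dioxan-4-yl]-1-oxohexan-3-yl 2-(triphenylphosphoranylidene)acetate | CCCCCCCCC[C@@H]1C[C@H](C[C@H](O[Si](C)(C)C(C)(C)C)C[C@H](CC=O)OC(=O)C=P(c2ccccc2)(c2ccccc2)c2ccccc2)OC(C)(C)O1 | intermediate
19 | (6S)-6-{(2S)-2-[(tert-butyldimethylsilyl)oxy]-3-[(4R,6R)-2,2-dimethyl-6-nonyl-1,3-dioxan-4-yl]propyl}-5,6-dihydro-2H-pyran-2-one | CCCCCCCCC[C@@H]1C[C@H](C[C@H](O[Si](C)(C)C(C)(C)C)C[C@@H]2CC=CC(=O)O2)OC(C)(C)O1 | intermediate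
20 | (6S)-6-[(2S,4R,6R)-2,4,6-trihydroxypentadecyl]-5,6-dihydro-2H-pyran-2-one | CCCCCCCCC[C@@H](O)C[C@@H](O)C[C@H](O)C[C@@H]1CC=CC(=O)O1 | target

Total step count: 10. Longest linear sequence: 10 steps (1 to 20).

Steps most likely to fail

Step 9 (proposed new method). The carboxylate may fail to add to the iminium ion at a useful rate because the addition is uphill and reversible, the phosphorus reagent may olefinate the aldehyde before the C–O bond exists, or the facial selectivity at C6 may be poor. The fallback uses known chemistry and builds the ring by acylation and ring-closing metathesis instead. It sets out from 14. Ozonolysis (O3, CH2Cl2, −78 °C; then PPh3) should give (3S)-3-[(tert-butyldimethylsilyl)oxy]-4-[(4R,6R)-2,2-dimethyl-6-nonyl-1,3-dioxan-4-yl]butanal F1. Krische allylation of this aldehyde (allyl acetate, the (S)-BINAP iridium catalyst of steps 1 and 3, isopropanol as hydrogen donor) should give (4S,6R)-6-[(tert-butyldimethylsilyl)oxy]-7-[(4R,6R)-2,2-dimethyl-6-nonyl-1,3-dioxan-4-yl]hept-1-en-4-ol F2, with the new carbinol anti to C8. Acryloyl chloride, Et3N and DMAP in CH2Cl2 should give (4S,6S)-6-[(tert-butyldimethylsilyl)oxy]-7-[(4R,6R)-2,2-dimethyl-6-nonyl-1,3-dioxan-4-yl]hept-1-en-4-yl prop-2-enoate F3. Ring-closing metathesis (second-generation Grubbs catalyst, CH2Cl2, 40 °C) then closes C3=C4, and the path comes back to the route at 19.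

Step 3. Site selectivity may be lost through dehydrogenation of the secondary carbinol, or the catalyst may not control the new center well enough in the presence of the free β-hydroxyl group. The fallback builds the syn-diol by substrate-controlled iodocyclization and sets out from 4. Boc2O and DMAP in MeCN should give tert-butyl (4R)-tridec-1-en-4-yl carbonate F4. IBr in toluene at −85 °C should cyclize it to the syn iodocarbonate (4R,6R)-4-(iodomethyl)-6-nonyl-1,3-dioxan-2-one F5. K2CO3 in MeOH should give the epoxy alcohol (2R)-1-[(2R)-oxiran-2-yl]undecan-2-ol F6. Vinylmagnesium bromide with catalytic CuI in THF at −40 °C opens the epoxide at its CH2 group, and the path comes back to the route at 8.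

Step 6. The catalyst may not override the intrinsic 1,3-bias of the β-alkoxy aldehyde, or the transient aldehyde may lose its β-oxygen by elimination under the basic conditions at 100 °C. The fallback uses stoichiometric reagent control at low temperature and sets out from 11. Dess–Martin periodinane in CH2Cl2 gives aldehyde 12, now isolated. Brown allylation with (+)-B-allyldiisopinocampheylborane (the reagent derived from (−)-α-pinene) in Et2O at −78 °C, followed by NaOH/H2O2, should give the anti product, and the path comes back to the route at 13. No compound outside the compound list arises on this path (F0).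

Further compounds
F1 | step 9 | (3S)-3-[(tert-butyldimethylsilyl)oxy]-4-[(4R,6R)-2,2-dimethyl-6-nonyl-1,3-dioxan-4-yl]butanal | CCCCCCCCC[C@@H]1C[C@H](C[C@H](O[Si](C)(C)C(C)(C)C)CC=O)OC(C)(C)O1
F2 | step 9 | (4S,6R)-6-[(tert-butyldimethylsilyl)oxy]-7-[(4R,6R)-2,2-dimethyl-6-nonyl-1,3-dioxan-4-yl]hept-1-en-4-ol | CCCCCCCCC[C@@H]1C[C@H](C[C@H](O[Si](C)(C)C(C)(C)C)C[C@@H](O)CC=C)OC(C)(C)O1
F3 | step 9 | (4S,6S)-6-[(tert-butyldimethylsilyl)oxy]-7-[(4R,6R)-2,2-dimethyl-6-nonyl-1,3-dioxan-4-yl]hept-1-en-4-yl prop-2-enoate | CCCCCCCCC[C@@H]1C[C@H](C[C@H](O[Si](C)(C)C(C)(C)C)C[C@@H](OC(=O)C=C)CC=C)OC(C)(C)O1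
F4 | step 3 | tert-butyl (4R)-tridec-1-en-4-yl carbonate | CCCCCCCCC[C@@H](OC(=O)OC(C)(C)C)CC=C
F5 | step 3 | (4R,6R)-4-(iodomethyl)-6-nonyl-1,3-dioxan-2-one | CCCCCCCCC[C@@H]1C[C@H](CI)OC(=O)O1
F6 | step 3 | (2R)-1-[(2R)-oxiran-2-yl]undecan-2-ol | CCCCCCCCC[C@@H](O)C[C@@H]1CO1
F0 | step 6 | none | none
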